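The spring flask is to be read at 28 h, twice the last time read in the noon run, and it has the noon charge, so the noon readings stand for its earlier hours.

| setting | noon | summer | spring |
|---|---|---|---|
| substrate | 0.500 M | 0.750 M | 0.500 M |
| partner | 0.750 M | 0.750 M | 0.750 M |
| catalyst | 0.00500 M | 0.00500 M | 0.00500 M |
| time |  |  | 28 h |

| run | time / h | [target] / M |
|---|---|---|
| noon run | 1.8 | 0.043 |
| noon run | 3.5 | 0.072 |
| noon run | 5.2 | 0.098 |
| noon run | 7.0 | 0.116 |
| noon run | 8.8 | 0.129 |
| noon run | 10 | 0.144 |
| noon run | 12 | 0.153 |
| noon run | 14 | 0.154 |
| summer run | 1.8 | 0.050 |
| summer run | 3.5 | 0.088 |
| summer run | 5.2 | 0.120 |
| summer run | 7.0 | 0.139 |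
| summer run | 8.8 | 0.164 |
| summer run | 10 | 0.173 |
| summer run | 12 | 0.181 |
| summer run | 14 | 0.195 |

(standard deviation of a reading: 0.003 M)

- the exponent of [substrate] in the starting rate at the charge of the noon run (at the point where two percent of the substrate have become target) (one fixed amount of target, the same in the runs compared)
- target in the spring run at 28 h, as a share of the substrate charged

- Overall: substrate + partner -> target, with catalyst as catalyst.
- Constant volume, constant temperature.
- What is held in complexes is read along with the free species.
- An order is taken over about fifteen percent of the charge, up and down.

Two chemists dispute the late hours. The first holds that the noon flask has reached equilibrium: between 12 h and 14 h, [target] gains 0.00100 M, less than the scatter of 0.003 M, so she expects [target] to stay near 0.154 M or a little above it.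

The second, whose reckoning I adopt, treats target as an intermediate in consecutive reactions, made and lost together, and works with the share left. He takes the first noon reading over its time as a starting rate, 0.0239 M/h. Multiplied by time, that rate gives a straight-line yardstick, which is not an amount in the flask: by 28 h it stands higher than the substrate charge. The kept share, the reading divided by the yardstick at the same time, is 0.460 at 14 h in the noon run.

If a constant fraction is kept over each equal stretch of time, shares multiply, so doubling the time squares the share. The noon share at 7.0 h is 0.694, and its square, 0.482, lies close to 0.460. Squaring 0.460 for 28 h gives 0.142 M of target in the spring flask, or 28.4% of the charge.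

The forecast takes the first chemist's side, with an exponent of 0.45 and 35%, seeing noon “levelling far short of full conversion”.

The simulation gives an exponent of 0.46 and 28.0%.

    catalyst + substrate ⇌ catalyst-substrate complex, settled at all times (2.150 /M)
    catalyst-substrate complex + partner ⇌ ternary complex, settled at all times (0.3310 /M)
    ternary complex → target + catalyst (45.72 /h)
    target → decomposed product (0.06408 /h)

A fit with the main steps alone leaves a root mean square residual of 5.4 scatter units. The spring result, read as a kept share, is 0.209, against the squared 0.212. In the summer run, the starting rate is 0.0278 M/h and the kept share at 7.0 h is 0.715. Squaring it and applying it to the yardstick at 14 h gives 0.199 M, against the 0.195 M read.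

The data are simulated with constants of no real substance.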